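**Retrosynthetic overview** (eudesmane numbering: ring A = C1–C5 and C10, ring B = C5–C10, C1' = benzylic carbon, C14 = methyl on C10, C15 = carbon on C4)

- Feature the route rests on: ring B with its stereocentres C5, C7 and C10, the C7 isopropenyl group and a C5 isopropenyl group (C3=C4–C15) are all present in (−)-β-elemene. Only the C2–C3 bond of ring A and the arylmethyl carbon C1' on C1 are missing.
- Target ⇒ MOM removal and two directed arene metalations (isobutyryl, formyl) on tris-MOM arene 20 ⇒ 4α-hydroxy-2-ketone 16, whose C2 oxygen is removed through the tosylhydrazone.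
- 16 ⇒ 3α,4α-epoxy-2-ketone 15 (C1 set by kinetic enolate protonation, C4 by α-epoxidation of the Δ3-en-2-one) ⇒ 2-hydroxy-4(15)-ene 10.
- 10 ⇒ aldehyde 9 by C2–C3 disconnection (type 2 carbonyl-ene). Ring A is the only ring made; ring B comes with elemene and the arene with phloroglucinol.
- 9 ⇒ diaryl cuprate from phloroglucinol tris-MOM ether + 2-substituted acrolein 3 ⇒ aldehyde 2 ⇒ vinyl group of β-elemene.

Key step: step 5

Remark on the chemistry: C1 is not under control before step 9, so 9–13 are pairs of C1 epimers and C1 is left open in their SMILES. The carbinol centre C2 of 10 is drawn axial (2β), as a concerted hydrogen transfer demands, and is destroyed in step 6.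

**Route**

Step 1
Reactants: 1 (−)-β-elemene
Product: 2 elema-3,11(12)-dien-2-al
Conditions: PdCl2(PhCN)2 (12 mol%), CuCl2·2H2O (12 mol%), AgNO2 (6 mol%), O2 (1 atm), t-BuOH/MeNO2 (15:1), rt
Reagents that add atoms: dioxygen O=O
Why: Nitrite-modified, aldehyde-selective Wacker oxidation: the monosubstituted vinyl group on quaternary C10 is the alkene that divalent palladium oxidises, the adjacent quaternary centre steers oxygen to the terminal carbon, and the two 1,1-disubstituted isopropenyl groups are poor Wacker substrates.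

Step 2
Reactants: 2 elema-3,11(12)-dien-2-al
Product: 3 1-methylene-elema-3,11(12)-dien-2-al
Conditions: 37% aq. HCHO, pyrrolidine (10 mol%), EtCO2H (10 mol%), i-PrOH, 45 °C
Reagents that add atoms: formaldehyde C=O
Why: Amine/acid-catalysed α-methylenation (Mannich condensation, then β-elimination of the amine) should work even next to the quaternary carbon because formaldehyde is the smallest electrophile, and it leaves the alkenes untouched.

Step 3
Reactants: 4 phloroglucinol
Product: 5 1,3,5-tris(methoxymethoxy)benzene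
Conditions: NaH, MOMCl, DMF, 0 °C → rt
Reagents that add atoms: chloromethyl methyl ether COCCl
Why: Williamson-type O-alkylation of the phenoxide gives the tris-MOM ether, whose oxygen atoms later direct every arene metalation.

Step 4
Reactants: 3 1-methylene-elema-3,11(12)-dien-2-al; 5 1,3,5-tris(methoxymethoxy)benzene
Product: 9 1-[2,4,6-tris(methoxymethoxy)benzyl]elema-3,11(12)-dien-2-al (both C1 epimers), via aryllithium 6 (not isolated), via diarylcuprate 7 (not isolated), via silyl enol ether 8 (not isolated)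
Conditions: 5 (2.4 equiv), n-BuLi, THF, 0 °C; CuBr·SMe2 (1.2 equiv), −40 °C; TMSCl, then 3, −78 → −40 °C; then 1 M aq. HCl, THF, 0 °C
Reagents that add atoms: none
Why: Directed ortho-lithiation between two OMOM groups, transmetalation to the Gilman diarylcuprate and TMSCl-accelerated conjugate addition should place the aryl group on the unhindered CH2 terminus of the enal (1,4 over 1,2 because the silyl chloride traps the copper adduct as the enol ether), and mild hydrolysis gives the aldehyde with uncontrolled protonation at C1.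

Step 5
Reactants: 9 1-[2,4,6-tris(methoxymethoxy)benzyl]elema-3,11(12)-dien-2-al (both C1 epimers)
Product: 10 1-[2,4,6-tris(methoxymethoxy)benzyl]selina-4(15),11-dien-2β-ol (both C1 epimers)
Conditions: Me2AlCl (2.5 equiv), CH2Cl2, −78 → −20 °C; aq. potassium sodium tartrate
Reagents that add atoms: none
Why: Me2AlCl binds the aldehyde oxygen and the C5 isopropenyl group acts as the ene: its CH2 terminus (C3) bonds to C2 while a hydrogen of its methyl group (C15) passes to oxygen through a six-centre array, leaving the exocyclic C4=C15 alkene; the closest known reaction type is the Lewis acid-promoted type 2 carbonyl-ene cyclisation of 5-methylhex-5-enals to 3-methylenecyclohexanols. Ring A closes as a six-membered chair by C2–C3 bond formation with the tether on the central ene carbon C4, and it is trans-fused because the C1 chain and the isopropenyl group are both equatorial on ring B of the elemane, so no ring-fusion centre is made or changed. The only new stereocentre is C2, and the concerted geometry should set it: the oxygen must sit axial (β) on the forming chair to reach the C15 hydrogen, hence the 2β-ol, and since step 6 removes this centre the 2α epimer from any stepwise pathway would serve equally. The step needs the C5 and not the C7 isopropenyl group to react, which ring size secures because C7 could only close a strained bridged ring, and it needs ene transfer in place of cationic Prins chemistry, which Me2AlCl secures by consuming the proton as methane when the aluminium alkoxide forms. Both C1 epimers of 9 can reach the chair (arylmethyl equatorial or axial), so the pair is carried on and C1 is set in step 9.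

Step 6
Reactants: 10 1-[2,4,6-tris(methoxymethoxy)benzyl]selina-4(15),11-dien-2β-ol (both C1 epimers)
Product: 11 1-[2,4,6-tris(methoxymethoxy)benzyl]selina-4(15),11-dien-2-one (both C1 epimers)
Conditions: Dess–Martin periodinane, NaHCO3, CH2Cl2, 0 °C → rt
Reagents that add atoms: none
Why: Dess–Martin oxidation of the secondary alcohol under buffered conditions gives the β,γ-unsaturated ketone and erases the C2 centre.

Step 7
Reactants: 11 1-[2,4,6-tris(methoxymethoxy)benzyl]selina-4(15),11-dien-2-one (both C1 epimers)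
Product: 12 1-[2,4,6-tris(methoxymethoxy)benzyl]eudesma-3,11-dien-2-one (both C1 epimers)
Conditions: DBU (0.3 equiv), CH2Cl2, rt
Reagents that add atoms: none
Why: Base-mediated alkene isomerisation: DBU removes the doubly activated C3 proton and reprotonation at C15 gives the conjugated Δ3-enone, while short contact with a weak base should leave the γ-proton at C5 and hence the ring fusion alone.

Step 8
Reactants: 12 1-[2,4,6-tris(methoxymethoxy)benzyl]eudesma-3,11-dien-2-one (both C1 epimers)
Product: 13 3α,4α-epoxy-1-[2,4,6-tris(methoxymethoxy)benzyl]eudesm-11-en-2-one (both C1 epimers)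
Conditions: 30% aq. H2O2, NaOH (0.3 equiv), MeOH, 0 °C
Reagents that add atoms: hydrogen peroxide OO
Why: Weitz–Scheffer nucleophilic epoxidation attacks only the enone (the isopropenyl group is inert to hydroperoxide anion), and the hydroperoxide should add to C4 on the α face, away from the axial C10 methyl group that is 1,3 to C4, which sets the 4α C–O bond.

Step 9
Reactants: 13 3α,4α-epoxy-1-[2,4,6-tris(methoxymethoxy)benzyl]eudesm-11-en-2-one (both C1 epimers)
Product: 15 3α,4α-epoxy-1β-[2,4,6-tris(methoxymethoxy)benzyl]eudesm-11-en-2-one, via lithium enolate 14 (not isolated)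
Conditions: LiN(i-Pr)2 (1.5 equiv), THF, −78 → −40 °C; then AcOH, THF, −78 °C
Reagents that add atoms: none
Why: The oxirane blocks enolisation towards C3, so the amide base can give only the C1(2)-enolate from either epimer, and kinetic protonation should come axially on the α face, anti to the adjacent axial C10 methyl group, which puts hydrogen 1α and the arylmethyl group 1β (equatorial).

Step 10
Reactants: 15 3α,4α-epoxy-1β-[2,4,6-tris(methoxymethoxy)benzyl]eudesm-11-en-2-one
Product: 16 4α-hydroxy-1β-[2,4,6-tris(methoxymethoxy)benzyl]eudesm-11-en-2-one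
Conditions: SmI2 (2.5 equiv), THF/MeOH, −90 °C
Reagents that add atoms: none
Why: Divalent samarium reduces the ketone to a ketyl that ejects the α C3–O bond of the oxirane (the known SmI2 reduction of α,β-epoxy ketones to β-hydroxy ketones), so the C4–O bond and its α configuration are kept and C1 is not touched at this temperature.

Step 11
Reactants: 16 4α-hydroxy-1β-[2,4,6-tris(methoxymethoxy)benzyl]eudesm-11-en-2-one
Product: 17 p-toluenesulfonylhydrazone of 16
Conditions: TsNHNH2, MeOH, 40 °C
Reagents that add atoms: p-toluenesulfonohydrazide Cc1ccc(cc1)S(=O)(=O)NN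
Why: Condensation of the ketone with the sulfonyl hydrazide under near-neutral conditions should give the tosylhydrazone without dehydration of the β-hydroxy ketone.

Step 12
Reactants: 17 p-toluenesulfonylhydrazone of 16
Product: 20 1β-[2,4,6-tris(methoxymethoxy)benzyl]eudesm-11-en-4α-ol, via boryl hydrazide 18 (not isolated), via diazene 19 (not isolated)
Conditions: catecholborane (4 equiv), CHCl3, 0 °C → rt; then NaOAc·3H2O, 60 °C
Reagents that add atoms: none
Why: Catecholborane reduction of a tosylhydrazone (a mild Caglioti-type deoxygenation): hydride adds to C=N, acetate then releases sulfinate to give the alkyl diazene, and loss of N2 leaves CH2 at C2 under conditions that should spare the alkene, the MOM ethers and the tertiary alcohol.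

Step 13
Reactants: 20 1β-[2,4,6-tris(methoxymethoxy)benzyl]eudesm-11-en-4α-ol
Product: 22 1β-[3-(1-hydroxy-2-methylpropyl)-2,4,6-tris(methoxymethoxy)benzyl]eudesm-11-en-4α-ol (carbinol epimers), via aryllithium 21 (not isolated)
Conditions: n-BuLi (2.5 equiv), THF, 0 °C; i-PrCHO, −78 °C → rt; H2O
Reagents that add atoms: isobutyraldehyde CC(C)C=O
Why: Directed ortho-metalation: after deprotonation of the tertiary hydroxyl, n-BuLi removes one of the two equivalent ring hydrogens flanked by OMOM groups, and the aryllithium adds to isobutyraldehyde.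

Step 14
Reactants: 22 1β-[3-(1-hydroxy-2-methylpropyl)-2,4,6-tris(methoxymethoxy)benzyl]eudesm-11-en-4α-ol (carbinol epimers)
Product: 24 1β-[3-formyl-5-(1-hydroxy-2-methylpropyl)-2,4,6-tris(methoxymethoxy)benzyl]eudesm-11-en-4α-ol (carbinol epimers), via aryllithium 23 (not isolated)
Conditions: n-BuLi (3.5 equiv), THF, 0 °C; DMF, 0 °C → rt; H2O
Reagents that add atoms: N,N-dimethylformamide CN(C)C=O
Why: A second directed ortho-metalation at the only remaining ring hydrogen (again between two OMOM groups, both hydroxyls being held as lithium alkoxides) followed by formylation with DMF gives the aryl aldehyde.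

Step 15
Reactants: 24 1β-[3-formyl-5-(1-hydroxy-2-methylpropyl)-2,4,6-tris(methoxymethoxy)benzyl]eudesm-11-en-4α-ol (carbinol epimers)
Product: 25 1β-[3-formyl-5-(2-methylpropanoyl)-2,4,6-tris(methoxymethoxy)benzyl]eudesm-11-en-4α-ol
Conditions: Dess–Martin periodinane, NaHCO3, CH2Cl2, rt
Reagents that add atoms: none
Why: Dess–Martin oxidation converts the secondary benzylic alcohol into the aryl isopropyl ketone and cannot oxidise the tertiary alcohol or take the aldehyde further.

Step 16
Reactants: 25 1β-[3-formyl-5-(2-methylpropanoyl)-2,4,6-tris(methoxymethoxy)benzyl]eudesm-11-en-4α-ol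
Product: 26 1β-[3-formyl-2,4,6-trihydroxy-5-(2-methylpropanoyl)benzyl]eudesm-11-en-4α-ol (CNP0498016.1)
Conditions: 1.25 M HCl in MeOH, THF, rt; aq. work-up
Reagents that add atoms: none
Why: Acid-catalysed acetal exchange with methanol removes the three aryl MOM ethers, each of which is ortho to a carbonyl group and so should cleave under acid mild enough to leave the tertiary alcohol and the isopropenyl group intact.

**Compound list**

1 | (−)-β-elemene (vinyl and methyl on C10, isopropenyl groups on C5 and C7) | C=C(C)[C@@H]1CC[C@@](C)(C=C)[C@H](C(C)=C)C1 | starting material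
2 | elema-3,11(12)-dien-2-al (the C10 vinyl group of 1 turned into CH2–CHO; C5, C7, C10 as in 1) | C=C(C)[C@@H]1CC[C@@](C)(CC=O)[C@H](C(C)=C)C1 | intermediate
3 | 1-methylene-elema-3,11(12)-dien-2-al (2-substituted acrolein, C10–C(=CH2)–CHO) | C=C(C)[C@@H]1CC[C@@](C)(C(=C)C=O)[C@H](C(C)=C)C1 | intermediate
4 | phloroglucinol (benzene-1,3,5-triol) | Oc1cc(O)cc(O)c1 | starting material
5 | 1,3,5-tris(methoxymethoxy)benzene | COCOc1cc(OCOC)cc(OCOC)c1 | intermediate
6 | 2,4,6-tris(methoxymethoxy)phenyllithium | [Li]c1c(OCOC)cc(OCOC)cc1OCOC | intermediate (not isolated)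
7 | lithium bis[2,4,6-tris(methoxymethoxy)phenyl]cuprate | [Li+].COCOc1cc(OCOC)c([Cu-]c2c(OCOC)cc(OCOC)cc2OCOC)c(OCOC)c1 | intermediate (not isolated)
8 | trimethylsilyl enol ether of 9 (C1=C2–OSiMe3, alkene geometry open) | C=C(C)[C@@H]1CC[C@@](C)(C(Cc2c(OCOC)cc(OCOC)cc2OCOC)=CO[Si](C)(C)C)[C@H](C(C)=C)C1 | intermediate (not isolated)
9 | 1-[2,4,6-tris(methoxymethoxy)benzyl]elema-3,11(12)-dien-2-al (C10–C1H(CH2Ar)–CHO; both C1 epimers, C1 open in the SMILES) | C=C(C)[C@@H]1CC[C@@](C)(C(Cc2c(OCOC)cc(OCOC)cc2OCOC)C=O)[C@H](C(C)=C)C1 | intermediate (key-step precursor)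
10 | 1-[2,4,6-tris(methoxymethoxy)benzyl]selina-4(15),11-dien-2β-ol (trans-decalin, 10β-CH3, 5α-H, 7β-isopropenyl, axial 2β-OH; both C1 epimers) | C=C(C)[C@@H]1CC[C@@]2(C)C(Cc3c(OCOC)cc(OCOC)cc3OCOC)[C@H](O)CC(=C)[C@@H]2C1 | intermediate (key-step product)
11 | 1-[2,4,6-tris(methoxymethoxy)benzyl]selina-4(15),11-dien-2-one (both C1 epimers) | C=C(C)[C@@H]1CC[C@@]2(C)C(Cc3c(OCOC)cc(OCOC)cc3OCOC)C(=O)CC(=C)[C@@H]2C1 | intermediate
12 | 1-[2,4,6-tris(methoxymethoxy)benzyl]eudesma-3,11-dien-2-one (both C1 epimers) | C=C(C)[C@@H]1CC[C@@]2(C)C(Cc3c(OCOC)cc(OCOC)cc3OCOC)C(=O)C=C(C)[C@@H]2C1 | intermediate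
13 | 3α,4α-epoxy-1-[2,4,6-tris(methoxymethoxy)benzyl]eudesm-11-en-2-one (both C1 epimers) | C=C(C)[C@@H]1CC[C@@]2(C)C(Cc3c(OCOC)cc(OCOC)cc3OCOC)C(=O)[C@H]4O[C@@]4(C)[C@@H]2C1 | intermediate
14 | lithium C1(2)-enolate of 13 | C=C(C)[C@@H]1CC[C@@]2(C)C(Cc3c(OCOC)cc(OCOC)cc3OCOC)=C(O[Li])[C@H]4O[C@@]4(C)[C@@H]2C1 | intermediate (not isolated)
15 | 3α,4α-epoxy-1β-[2,4,6-tris(methoxymethoxy)benzyl]eudesm-11-en-2-one (1α-H, arylmethyl equatorial) | C=C(C)[C@@H]1CC[C@@]2(C)[C@H](Cc3c(OCOC)cc(OCOC)cc3OCOC)C(=O)[C@H]4O[C@@]4(C)[C@@H]2C1 | intermediate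
16 | 4α-hydroxy-1β-[2,4,6-tris(methoxymethoxy)benzyl]eudesm-11-en-2-one (4β-CH3 axial, 4α-OH equatorial) | C=C(C)[C@@H]1CC[C@@]2(C)[C@H](Cc3c(OCOC)cc(OCOC)cc3OCOC)C(=O)C[C@@](C)(O)[C@@H]2C1 | intermediate
17 | p-toluenesulfonylhydrazone of 16 (C=N geometry open) | C=C(C)[C@@H]1CC[C@@]2(C)[C@H](Cc3c(OCOC)cc(OCOC)cc3OCOC)C(=NNS(=O)(=O)c4ccc(C)cc4)C[C@@](C)(O)[C@@H]2C1 | intermediate
18 | N-(1,3,2-benzodioxaborol-2-yl)-N'-tosyl hydrazide from hydride addition at C2 of 17 (C2 open; tertiary hydroxyl drawn free) | C=C(C)[C@@H]1CC[C@@]2(C)[C@H](Cc3c(OCOC)cc(OCOC)cc3OCOC)C(N(NS(=O)(=O)c4ccc(C)cc4)B5Oc6ccccc6O5)C[C@@](C)(O)[C@@H]2C1 | intermediate (not isolated)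
19 | C2 diazene (C2–N=NH, C2 open) | C=C(C)[C@@H]1CC[C@@]2(C)[C@H](Cc3c(OCOC)cc(OCOC)cc3OCOC)C(N=N)C[C@@](C)(O)[C@@H]2C1 | intermediate (not isolated)
20 | 1β-[2,4,6-tris(methoxymethoxy)benzyl]eudesm-11-en-4α-ol | C=C(C)[C@@H]1CC[C@@]2(C)[C@H](Cc3c(OCOC)cc(OCOC)cc3OCOC)CC[C@@](C)(O)[C@@H]2C1 | intermediate
21 | dilithio derivative of 20 (lithium alkoxide on the C4 oxygen, aryllithium at C3') | C=C(C)[C@@H]1CC[C@@]2(C)[C@H](Cc3c(OCOC)c([Li])c(OCOC)cc3OCOC)CC[C@@](C)(O[Li])[C@@H]2C1 | intermediate (not isolated)
22 | 1β-[3-(1-hydroxy-2-methylpropyl)-2,4,6-tris(methoxymethoxy)benzyl]eudesm-11-en-4α-ol (carbinol epimers) | C=C(C)[C@@H]1CC[C@@]2(C)[C@H](Cc3c(OCOC)c(C(O)C(C)C)c(OCOC)cc3OCOC)CC[C@@](C)(O)[C@@H]2C1 | intermediate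
23 | trilithio derivative of 22 (two lithium alkoxides, aryllithium at C5') | C=C(C)[C@@H]1CC[C@@]2(C)[C@H](Cc3c(OCOC)c(C(O[Li])C(C)C)c(OCOC)c([Li])c3OCOC)CC[C@@](C)(O[Li])[C@@H]2C1 | intermediate (not isolated)
24 | 1β-[3-formyl-5-(1-hydroxy-2-methylpropyl)-2,4,6-tris(methoxymethoxy)benzyl]eudesm-11-en-4α-ol (carbinol epimers) | C=C(C)[C@@H]1CC[C@@]2(C)[C@H](Cc3c(OCOC)c(C(O)C(C)C)c(OCOC)c(C=O)c3OCOC)CC[C@@](C)(O)[C@@H]2C1 | intermediate
25 | 1β-[3-formyl-5-(2-methylpropanoyl)-2,4,6-tris(methoxymethoxy)benzyl]eudesm-11-en-4α-ol | C=C(C)[C@@H]1CC[C@@]2(C)[C@H](Cc3c(OCOC)c(C(=O)C(C)C)c(OCOC)c(C=O)c3OCOC)CC[C@@](C)(O)[C@@H]2C1 | intermediate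
26 | 1β-[3-formyl-2,4,6-trihydroxy-5-(2-methylpropanoyl)benzyl]eudesm-11-en-4α-ol (CNP0498016.1) | C=C(C)[C@@H]1CC[C@@]2(C)[C@H](Cc3c(O)c(C=O)c(O)c(C(=O)C(C)C)c3O)CC[C@@](C)(O)[C@@H]2C1 | target

**Step count**

Total: 16 steps. Longest linear sequence: 15 steps (steps 1, 2 and 4–16 from β-elemene); step 3 is the one-step branch to the arene.

**Steps most likely to fail**

1. Step 5 (key step). What may go wrong: the six MOM oxygen atoms hold or are cleaved by the aluminium Lewis acid, the activated aldehyde is attacked by the electron-rich arene of a second molecule, or the epimer that must carry the arylmethyl group axial closes too slowly, so that cyclisation stalls or turns cationic.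
Fallback, from 2 back to 12: the same ring closure is run before the arene is attached. Me2AlCl (CH2Cl2, −78 °C) should convert 2 into selina-4(15),11-dien-2β-ol F1. Dess–Martin oxidation gives selina-4(15),11-dien-2-one F2, and DBU gives eudesma-3,11-dien-2-one F3. Kinetic deprotonation at C1 (LiN(i-Pr)2, THF, −78 °C) and Mannich reaction with CH2=NMe2+ I− give 1-(dimethylaminomethyl)eudesma-3,11-dien-2-one F4. MeI gives the trimethylammonium iodide F5, and NaHCO3 eliminates trimethylamine to give 1-methylene-eudesma-3,11-dien-2-one F6. Cuprate 7 with TMSCl should add the aryl group to the exocyclic CH2 terminus (the other enone terminus, C4, is β,β-disubstituted and slower) to give silyl dienol ether F7. Hydrolysis (1 M aq. HCl, THF, 0 °C) protonates C1, expected mainly on the α face, and returns the route to 12 ahead of step 8; step 9 stays in place as the safeguard for C1.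

2. Step 4. What may go wrong: 1,2-addition competes with 1,4-addition, or aryl transfer from a cuprate with two ortho substituents on each ring is so slow that the enal polymerises.
Fallback, from 2 back to 9: the C1–C1' connection is made as a C=C bond and then reduced. 2,4,6-Trihydroxybenzaldehyde (commercial) is protected (NaH, MOMCl, DMF) as 2,4,6-tris(methoxymethoxy)benzaldehyde F8. Crossed aldol condensation of 2 with F8, which cannot enolise (KOH, MeOH, slow addition of 2 to excess F8), should give 1-[2,4,6-tris(methoxymethoxy)benzylidene]elema-3,11(12)-dien-2-al F9. Conjugate reduction with [(Ph3P)CuH]6 (PhMe, H2O, rt), which leaves isolated alkenes alone, gives 9, and the route resumes at step 5.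

3. Step 9. What may go wrong: incomplete deprotonation of the epimer whose C1 hydrogen is equatorial, or poor facial selectivity in the protonation, so that the 1α epimer persists.
Fallback, from 13 back to 16: C1 is set by thermodynamic control in the saturated chair in place of kinetic protonation. The epimer pair 13 is opened with SmI2 as in step 10, which gives 16 mixed with 4α-hydroxy-1α-[2,4,6-tris(methoxymethoxy)benzyl]eudesm-11-en-2-one F10. In this saturated ring the axial arylmethyl group of F10 meets the two syn-axial hydrogens on C3 and C5, so equilibration through the C1 enol (DBU, PhMe, rt, conditions too mild for β-elimination of the tertiary hydroxyl) should move the mixture towards 16. The remaining minor epimer is separated and recycled, and the route resumes at step 11.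

**Further compounds**

F1 | step 5 | selina-4(15),11-dien-2β-ol | C=C(C)[C@@H]1CC[C@@]2(C)C[C@H](O)CC(=C)[C@@H]2C1
F2 | step 5 | selina-4(15),11-dien-2-one | C=C(C)[C@@H]1CC[C@@]2(C)CC(=O)CC(=C)[C@@H]2C1
F3 | step 5 | eudesma-3,11-dien-2-one | C=C(C)[C@@H]1CC[C@@]2(C)CC(=O)C=C(C)[C@@H]2C1
F4 | step 5 | 1-(dimethylaminomethyl)eudesma-3,11-dien-2-one (C1 open) | C=C(C)[C@@H]1CC[C@@]2(C)C(CN(C)C)C(=O)C=C(C)[C@@H]2C1
F5 | step 5 | trimethylammonium iodide of F4 (C1 open) | [I-].C=C(C)[C@@H]1CC[C@@]2(C)C(C[N+](C)(C)C)C(=O)C=C(C)[C@@H]2C1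
F6 | step 5 | 1-methylene-eudesma-3,11-dien-2-one | C=C(C)[C@@H]1CC[C@@]2(C)C(=C)C(=O)C=C(C)[C@@H]2C1
F7 | step 5 | 2-trimethylsilyloxy-1-[2,4,6-tris(methoxymethoxy)benzyl]eudesma-1,3,11-triene | C=C(C)[C@@H]1CC[C@@]2(C)C(Cc3c(OCOC)cc(OCOC)cc3OCOC)=C(O[Si](C)(C)C)C=C(C)[C@@H]2C1
F8 | step 4 | 2,4,6-tris(methoxymethoxy)benzaldehyde | COCOc1cc(OCOC)c(C=O)c(OCOC)c1
F9 | step 4 | 1-[2,4,6-tris(methoxymethoxy)benzylidene]elema-3,11(12)-dien-2-al (alkene geometry open) | C=C(C)[C@@H]1CC[C@@](C)(C(C=O)=Cc2c(OCOC)cc(OCOC)cc2OCOC)[C@H](C(C)=C)C1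
F10 | step 9 | 4α-hydroxy-1α-[2,4,6-tris(methoxymethoxy)benzyl]eudesm-11-en-2-one | C=C(C)[C@@H]1CC[C@@]2(C)[C@@H](Cc3c(OCOC)cc(OCOC)cc3OCOC)C(=O)C[C@@](C)(O)[C@@H]2C1
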